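**Plan**

- Cuts: (1) the diaryl ether bond between the ring A carbon and the bridging oxygen, which stays on ring B; (2) the C9–C10 single bond next to the (E)-alkene (chain numbered C1 = carbinol carbon to C14 = CH2 on ring A); (3) C1–C2; (4) the C–O bond of the central ring B oxygen.
- Enabling feature: ring A is a resorcinol ring whose ether carbon (C1) and hydroxyl carbon (C3) are meta. A 1,2-aryne of ring A (C1≡C2) that carries the C3 oxygen therefore takes an oxygen nucleophile at C1. The second resorcinol oxygen supplies the C1 triflate, and C2, between the two oxygens, is silylated by directed lithiation.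
- Ring B is a 1,2,3-trioxygenated ring. Its central oxygen, the nucleophile, is put between two OMOM groups by the same kind of directed lithiation, so both rings come from simple 3,5-dioxygenated benzenes.
- Forward: a ring A fragment (o-silylaryl triflate with a pentenyl chain, 5 steps) and a ring B fragment (phenol with an (E)-iodononenyl carbinol chain, 7 steps) are joined at C9–C10 by B-alkyl Suzuki–Miyaura coupling. The 22-membered ring is then closed at the ether bond by fluoride-induced aryne capture, and global deprotection ends the route.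
- Stereochemistry: the (R)-carbinol comes from asymmetric transfer hydrogenation of an aryl alkyl ketone. The (E)-alkene comes from syn-hydrozirconation/iodinolysis of a terminal alkyne and a stereoretentive coupling.

Key step: step 14

Assumption: the carbinol carbon of the target is R by the CIP rules (OH > aryl > CH2 > H), and 5-bromoresorcinol, pent-4-enylzinc bromide (THF solution), 3,5-dihydroxybenzonitrile and 8-bromooct-1-yne are taken as purchasable.

**Route**

Step 1
Reactants: 1 5-bromobenzene-1,3-diol (5-bromoresorcinol)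
Product: 2 3-bromo-5-(methoxymethoxy)phenol
Conditions: MOMCl (1.0 equiv), iPr2NEt, CH2Cl2–THF, 0 °C to rt
Reagents that add atoms: chloromethyl methyl ether (MOMCl), COCCl
Why: Williamson-type O-alkylation with the α-chloro ether; with one equivalent of MOMCl the symmetric diol is mono-protected statistically, the mono-ether should be separable from bis-ether and recovered 1 (both recyclable), and this desymmetrisation decides which resorcinol oxygen stays on ring A and which is later sacrificed as the triflate.

Step 2
Reactants: 2 3-bromo-5-(methoxymethoxy)phenol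
Product: 3 3-bromo-5-(methoxymethoxy)phenyl N-isopropylcarbamate
Conditions: i-PrNCO, Et3N (cat.), CH2Cl2, rt
Reagents that add atoms: isopropyl isocyanate, CC(C)N=C=O
Why: Amine-catalysed addition of the phenol to the isocyanate (carbamoylation) installs an N-monosubstituted carbamate that serves as ortho-director in step 4 and is removable under mild base in step 5.

Step 3
Reactants: 3 3-bromo-5-(methoxymethoxy)phenyl N-isopropylcarbamate; 4 pent-4-en-1-ylzinc bromide
Product: 5 3-(methoxymethoxy)-5-(pent-4-en-1-yl)phenyl N-isopropylcarbamate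
Conditions: Pd(dppf)Cl2·CH2Cl2 (5 mol%), THF, 50 °C (4: 2.2 equiv)
Reagents that add atoms: none
Why: Negishi sp2–sp3 cross-coupling: zerovalent palladium inserts into the aryl C–Br bond, the primary alkylzinc transmetalates and the wide-bite-angle dppf ligand favours reductive elimination over β-hydride elimination, while the weakly basic organozinc (the excess covers the N–H) tolerates carbamate, acetal and terminal alkene.

Step 4
Reactants: 5 3-(methoxymethoxy)-5-(pent-4-en-1-yl)phenyl N-isopropylcarbamate
Product: 9 3-(methoxymethoxy)-5-(pent-4-en-1-yl)-2-(trimethylsilyl)phenyl N-isopropylcarbamate, via N-silyl carbamate 6 (not isolated), via aryllithium 7 (not isolated), via C-silylated N-silyl carbamate 8 (not isolated)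
Conditions: TBSOTf, TMEDA, Et2O, 0 °C to rt; n-BuLi, TMEDA, −78 °C; TMSCl, −78 °C to rt; sat. aq. NH4Cl
Reagents that add atoms: chlorotrimethylsilane (TMSCl), C[Si](C)(C)Cl
Why: Directed ortho-metalation: in situ N-silylation prevents deprotonation of the carbamate N–H and loss of isocyanate (and uses up the silyl triflate before it can activate the MOM acetal), n-BuLi·TMEDA then removes the C2 proton, the only one flanked by both the O-carbamate and the OMOM director, TMSCl traps the aryllithium and the N–Si bond is hydrolysed on work-up.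

Step 5
Reactants: 9 3-(methoxymethoxy)-5-(pent-4-en-1-yl)-2-(trimethylsilyl)phenyl N-isopropylcarbamate
Product: 11 3-(methoxymethoxy)-5-(pent-4-en-1-yl)-2-(trimethylsilyl)phenyl trifluoromethanesulfonate (ring A fragment), via 2-silylphenol 10 (not isolated)
Conditions: DBU, Et2NH, MeCN, 40 °C; then PhNTf2, rt
Reagents that add atoms: N-phenylbis(trifluoromethanesulfonimide) (PhNTf2), O=S(=O)(N(c1ccccc1)S(=O)(=O)C(F)(F)F)C(F)(F)F
Why: E1cB cleavage of the N-monosubstituted carbamate by DBU (the isocyanate is scavenged by Et2NH as a urea) frees the hindered 2-silylphenoxide, which is triflated in the same pot with PhNTf2 to give the o-silylaryl triflate aryne precursor; alkene, acetal and C–Si bond are inert to these mild bases.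

Step 6
Reactants: 12 3,5-dihydroxybenzonitrile
Product: 13 3,5-bis(methoxymethoxy)benzonitrile
Conditions: MOMCl (2.5 equiv), iPr2NEt, CH2Cl2, 0 °C to rt
Reagents that add atoms: chloromethyl methyl ether (MOMCl), COCCl
Why: Double Williamson-type O-alkylation of both phenols with MOMCl; the nitrile is inert and the two OMOM groups will later direct lithiation to the carbon between them.

Step 7
Reactants: 14 8-bromooct-1-yne
Product: 16 (8-bromooct-1-yn-1-yl)trimethylsilane, via lithium acetylide 15 (not isolated)
Conditions: n-BuLi, THF, −78 °C; TMSCl, −78 °C to rt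
Reagents that add atoms: chlorotrimethylsilane (TMSCl), C[Si](C)(C)Cl
Why: Deprotonation of the terminal alkyne is much faster than lithium–bromine exchange of the primary bromide at −78 °C, and C-silylation of the acetylide masks the acidic C–H so that a Grignard reagent can be made from the bromide.

Step 8
Reactants: 13 3,5-bis(methoxymethoxy)benzonitrile; 16 (8-bromooct-1-yn-1-yl)trimethylsilane
Product: 19 1-[3,5-bis(methoxymethoxy)phenyl]-9-(trimethylsilyl)non-8-yn-1-one, via Grignard reagent 17 (not isolated), via magnesium ketiminate 18 (not isolated)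
Conditions: 16, Mg, THF, rt to 40 °C; then 13, CuBr·SMe2 (5 mol%), THF, 50 °C; then 10% aq. citric acid, rt
Reagents that add atoms: water, O
Why: Grignard addition to the aryl nitrile (copper bromide catalysis for rate) stops at the magnesium ketiminate, so no tertiary alcohol can form, and hydrolysis at pH 3–4, which aryl MOM acetals and the silylalkyne should survive, gives the aryl alkyl ketone.

Step 9
Reactants: 19 1-[3,5-bis(methoxymethoxy)phenyl]-9-(trimethylsilyl)non-8-yn-1-one
Product: 20 (1R)-1-[3,5-bis(methoxymethoxy)phenyl]-9-(trimethylsilyl)non-8-yn-1-ol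
Conditions: RuCl[(R,R)-TsDPEN](p-cymene) (1 mol%), HCO2H–Et3N (5:2), rt
Reagents that add atoms: none
Why: Noyori–Ikariya asymmetric transfer hydrogenation: the ruthenium hydride/N–H pair of the (R,R)-TsDPEN complex transfers hydride and proton through a six-membered transition state in which the aryl group is held by a CH/π contact with the η6-arene, which sets the (R)-carbinol centre in the same sense as for acetophenone, and the formate conditions leave the alkyne untouched (no hydroboration as with borane reagents).

Step 10
Reactants: 20 (1R)-1-[3,5-bis(methoxymethoxy)phenyl]-9-(trimethylsilyl)non-8-yn-1-ol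
Product: 21 tert-butyl{[(1R)-1-[3,5-bis(methoxymethoxy)phenyl]-9-(trimethylsilyl)non-8-yn-1-yl]oxy}dimethylsilane
Conditions: TBSCl, imidazole, DMF, rt
Reagents that add atoms: tert-butyldimethylsilyl chloride (TBSCl), CC(C)(C)[Si](C)(C)Cl
Why: Imidazole-promoted silylation of the secondary alcohol gives a bulky, non-coordinating ether that cannot steer the next lithiation to C2/C6 and keeps the carbinol oxygen out of the aryne step; the stereocentre is not touched.

Step 11
Reactants: 21 tert-butyl{[(1R)-1-[3,5-bis(methoxymethoxy)phenyl]-9-(trimethylsilyl)non-8-yn-1-yl]oxy}dimethylsilane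
Product: 24 4-[(1R)-1-{[tert-butyl(dimethyl)silyl]oxy}non-8-yn-1-yl]-2,6-bis(methoxymethoxy)phenol, via aryllithium 22 (not isolated), via dimethyl arylboronate 23 (not isolated)
Conditions: n-BuLi, TMEDA, THF, −20 °C; B(OMe)3, −78 °C to rt; then NaOH, H2O2, MeOH–H2O, 0 °C to rt
Reagents that add atoms: hydrogen peroxide, OO
Why: Directed ortho-metalation at C4 of ring B, the carbon between the two cooperating OMOM directors, then borylation and alkaline peroxide oxidation (1,2-aryl shift from boron to oxygen) install the third ring B oxygen as a free phenol, and the methanolic hydroxide of the oxidation medium also cleaves the alkynyl C–Si bond to release the terminal alkyne.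

Step 12
Reactants: 24 4-[(1R)-1-{[tert-butyl(dimethyl)silyl]oxy}non-8-yn-1-yl]-2,6-bis(methoxymethoxy)phenol
Product: 26 4-[(1R,8E)-1-{[tert-butyl(dimethyl)silyl]oxy}-9-iodonon-8-en-1-yl]-2,6-bis(methoxymethoxy)phenol (ring B fragment), via alkenylzirconocene 25 (not isolated)
Conditions: Cp2Zr(H)Cl (2.5 equiv), THF, rt; then I2, THF, 0 °C
Reagents that add atoms: iodine, II
Why: syn-Hydrozirconation places zirconium on the terminal alkyne carbon and iodinolysis of the C–Zr bond occurs with retention, so the (E)-vinyl iodide is formed stereospecifically; the phenol consumes one equivalent of Cp2Zr(H)Cl as a zirconium phenoxide that is hydrolysed on work-up.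

Step 13
Reactants: 11 3-(methoxymethoxy)-5-(pent-4-en-1-yl)-2-(trimethylsilyl)phenyl trifluoromethanesulfonate; 26 4-[(1R,8E)-1-{[tert-butyl(dimethyl)silyl]oxy}-9-iodonon-8-en-1-yl]-2,6-bis(methoxymethoxy)phenol
Product: 28 5-[(6E,14R)-14-{[tert-butyl(dimethyl)silyl]oxy}-14-[4-hydroxy-3,5-bis(methoxymethoxy)phenyl]tetradec-6-en-1-yl]-3-(methoxymethoxy)-2-(trimethylsilyl)phenyl trifluoromethanesulfonate (seco-phenol), via B-alkyl-9-BBN borane 27 (not isolated)
Conditions: 11, 9-BBN, THF, 0 °C to rt; then 26, Pd(dppf)Cl2·CH2Cl2 (10 mol%), AsPh3, aq. K3PO4, DMF–THF, rt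
Reagents that add atoms: none
Why: B-alkyl Suzuki–Miyaura coupling: 9-BBN hydroborates the terminal alkene of 11 at the terminal carbon and the B-alkyl group is transferred to the vinylpalladium species with retention of the (E)-geometry, oxidative addition of zerovalent palladium to the vinyl iodide at room temperature being much faster than to the electron-rich aryl triflate shielded by its ortho TMS group, while the fluoride-free phosphate base leaves the C–Si bond (and so the aryne precursor) intact.

Step 14
Reactants: 28 seco-phenol (o-silylaryl triflate on ring A, free C4 phenol on ring B)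
Product: 31 O-TBS tri-O-MOM derivative of the target (22-membered macrocycle: ring A C1–O–C4 ring B, ring A C5–(CH2)5–CH=CH–(CH2)6–CH(OTBS)–ring B C1; R, E), via aryne cesium phenoxide 29 (not isolated), via macrocyclic arylcesium 30 (not isolated)
Conditions: CsF (5 equiv), MeCN–toluene (1:1), 1 mM, syringe-pump addition of 28 over 12 h, rt
Reagents that add atoms: none
Why: Proposed new method: fluoride attacks the C2 trimethylsilyl group of ring A and the C1 triflate leaves, which gives the 3-(methoxymethoxy)-1,2-aryne 29 whose tethered ring B phenol is held as its cesium phenoxide by the same base; the phenoxide oxygen adds to C1 and the aryl anion 30 at C2 is protonated, a formal insertion of the aryne into the phenol O–H bond. The closest known reaction type is the intermolecular, transition-metal-free O-arylation of phenols (2,6-disubstituted ones included) with o-silylaryl triflates and CsF, and intramolecular capture of arynes by tethered heteroatom nucleophiles is known for five- to seven-membered rings, but a macrocyclising capture is not established. The 22-membered ring is closed by intramolecular nucleophilic addition of the phenoxide oxygen to the in-plane π bond of the aryne (a large-ring closure onto an unhindered sp-type carbon), and it should beat oligomerisation because at 1 mM with slow, fluoride-limited release of the aryne the only phenoxide near each aryne is its own, the addition being very fast while fluoride and acetonitrile are slow traps. No stereocentre is formed, and the (R)-carbinol (as its TBS ether) and the (E)-alkene do not take part. The step needs regioselectivity for C1 over C2, secured by the inductively withdrawing C3 OMOM group that distorts the aryne so that the nucleophile attacks the distal carbon and the charge develops next to oxygen, and chemoselectivity for the phenoxide, secured because every other hydroxyl is an acetal or silyl ether. The activating groups are traceless, since silicon and triflate leave in the event and the electron-rich ring A never needs an electron-withdrawing auxiliary.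

Step 15
Reactants: 31 O-TBS tri-O-MOM derivative of the target
Product: 34 target (R, E), via tris(trimethylsilyl) ether 32 (not isolated), via triphenol TBS ether 33 (not isolated)
Conditions: TMSOTf, 2,2′-bipyridyl, CH2Cl2, 0 °C to rt; H2O; then TBAF, THF, rt
Reagents that add atoms: none
Why: Silyl triflate activation in the presence of 2,2′-bipyridyl converts each aryl MOM acetal through an N-(methoxymethyl)bipyridinium salt into an aryl trimethylsilyl ether without free Brønsted acid, so the ionisable benzylic C–O bond should keep its (R)-configuration and the (E)-alkene is untouched; water then hydrolyses the aryl silyl ethers and fluoride removes the TBS group.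

**Compound list**

1 | 5-bromobenzene-1,3-diol | Oc1cc(O)cc(Br)c1 | starting material
2 | 3-bromo-5-(methoxymethoxy)phenol | COCOc1cc(O)cc(Br)c1 | intermediate
3 | 3-bromo-5-(methoxymethoxy)phenyl N-isopropylcarbamate | CC(C)NC(=O)Oc1cc(OCOC)cc(Br)c1 | intermediate
4 | pent-4-en-1-ylzinc bromide | C=CCCC[Zn]Br | starting material
5 | 3-(methoxymethoxy)-5-(pent-4-en-1-yl)phenyl N-isopropylcarbamate | CC(C)NC(=O)Oc1cc(OCOC)cc(CCCC=C)c1 | intermediate
6 | N-(tert-butyldimethylsilyl) derivative of 5 | CC(C)N([Si](C)(C)C(C)(C)C)C(=O)Oc1cc(OCOC)cc(CCCC=C)c1 | intermediate (not isolated)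
7 | 2-lithio derivative of 6 (lithium between O-carbamate and OMOM) | CC(C)N([Si](C)(C)C(C)(C)C)C(=O)Oc1cc(CCCC=C)cc(OCOC)c1[Li] | intermediate (not isolated)
8 | 2-(trimethylsilyl) derivative of 6 | CC(C)N([Si](C)(C)C(C)(C)C)C(=O)Oc1cc(CCCC=C)cc(OCOC)c1[Si](C)(C)C | intermediate (not isolated)
9 | 3-(methoxymethoxy)-5-(pent-4-en-1-yl)-2-(trimethylsilyl)phenyl N-isopropylcarbamate | CC(C)NC(=O)Oc1cc(CCCC=C)cc(OCOC)c1[Si](C)(C)C | intermediate
10 | 3-(methoxymethoxy)-5-(pent-4-en-1-yl)-2-(trimethylsilyl)phenol | Oc1cc(CCCC=C)cc(OCOC)c1[Si](C)(C)C | intermediate (not isolated)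
11 | 3-(methoxymethoxy)-5-(pent-4-en-1-yl)-2-(trimethylsilyl)phenyl trifluoromethanesulfonate | C=CCCCc1cc(OCOC)c([Si](C)(C)C)c(OS(=O)(=O)C(F)(F)F)c1 | intermediate
12 | 3,5-dihydroxybenzonitrile | N#Cc1cc(O)cc(O)c1 | starting material
13 | 3,5-bis(methoxymethoxy)benzonitrile | N#Cc1cc(OCOC)cc(OCOC)c1 | intermediate
14 | 8-bromooct-1-yne | C#CCCCCCCBr | starting material
15 | lithium 8-bromooct-1-yn-1-ide | [Li]C#CCCCCCCBr | intermediate (not isolated)
16 | (8-bromooct-1-yn-1-yl)trimethylsilane | C[Si](C)(C)C#CCCCCCCBr | intermediate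
17 | [8-(trimethylsilyl)oct-7-yn-1-yl]magnesium bromide | C[Si](C)(C)C#CCCCCCC[Mg]Br | intermediate (not isolated)
18 | N-bromomagnesio ketimine of 19 | COCOc1cc(OCOC)cc(c1)C(=N[Mg]Br)CCCCCCC#C[Si](C)(C)C | intermediate (not isolated)
19 | 1-[3,5-bis(methoxymethoxy)phenyl]-9-(trimethylsilyl)non-8-yn-1-one | COCOc1cc(OCOC)cc(c1)C(=O)CCCCCCC#C[Si](C)(C)C | intermediate
20 | (1R)-1-[3,5-bis(methoxymethoxy)phenyl]-9-(trimethylsilyl)non-8-yn-1-ol | COCOc1cc(OCOC)cc(c1)[C@H](O)CCCCCCC#C[Si](C)(C)C | intermediate
21 | tert-butyl{[(1R)-1-[3,5-bis(methoxymethoxy)phenyl]-9-(trimethylsilyl)non-8-yn-1-yl]oxy}dimethylsilane | COCOc1cc(OCOC)cc(c1)[C@H](O[Si](C)(C)C(C)(C)C)CCCCCCC#C[Si](C)(C)C | intermediate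
22 | 4-lithio derivative of 21 (lithium between the two OMOM groups) | COCOc1cc(cc(OCOC)c1[Li])[C@H](O[Si](C)(C)C(C)(C)C)CCCCCCC#C[Si](C)(C)C | intermediate (not isolated)
23 | dimethyl arylboronate from 22 | COCOc1cc(cc(OCOC)c1B(OC)OC)[C@H](O[Si](C)(C)C(C)(C)C)CCCCCCC#C[Si](C)(C)C | intermediate (not isolated)
24 | 4-[(1R)-1-{[tert-butyl(dimethyl)silyl]oxy}non-8-yn-1-yl]-2,6-bis(methoxymethoxy)phenol | COCOc1cc(cc(OCOC)c1O)[C@H](O[Si](C)(C)C(C)(C)C)CCCCCCC#C | intermediate
25 | (E)-alkenylzirconocene chloride from 24, phenol held as zirconium phenoxide | COCOc1cc(cc(OCOC)c1O[Zr](Cl)(C1C=CC=C1)C1C=CC=C1)[C@H](O[Si](C)(C)C(C)(C)C)CCCCCC/C=C/[Zr](Cl)(C1C=CC=C1)C1C=CC=C1 | intermediate (not isolated)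
26 | 4-[(1R,8E)-1-{[tert-butyl(dimethyl)silyl]oxy}-9-iodonon-8-en-1-yl]-2,6-bis(methoxymethoxy)phenol | COCOc1cc(cc(OCOC)c1O)[C@H](O[Si](C)(C)C(C)(C)C)CCCCCC/C=C/I | intermediate
27 | B-alkyl-9-BBN adduct of 11 (boron on the terminal chain carbon) | C[Si](C)(C)c1c(OCOC)cc(CCCCCB2C3CCCC2CCC3)cc1OS(=O)(=O)C(F)(F)F | intermediate (not isolated)
28 | 5-[(6E,14R)-14-{[tert-butyl(dimethyl)silyl]oxy}-14-[4-hydroxy-3,5-bis(methoxymethoxy)phenyl]tetradec-6-en-1-yl]-3-(methoxymethoxy)-2-(trimethylsilyl)phenyl trifluoromethanesulfonate | COCOc1cc(cc(OCOC)c1O)[C@H](O[Si](C)(C)C(C)(C)C)CCCCCC/C=C/CCCCCc1cc(OCOC)c([Si](C)(C)C)c(OS(=O)(=O)C(F)(F)F)c1 | intermediate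
29 | ring A 3-(methoxymethoxy)-1,2-aryne carrying the ring B cesium phenoxide | [Cs+].COCOc1cc(cc(OCOC)c1[O-])[C@H](O[Si](C)(C)C(C)(C)C)CCCCCC/C=C/CCCCCC1=CC#CC(OCOC)=C1 | intermediate (not isolated)
30 | macrocyclic arylcesium (carbanion at ring A C2, between the ether carbon and the OMOM carbon) | [Cs+].COCOc1cc2cc([c-]1)Oc1c(OCOC)cc(cc1OCOC)[C@H](O[Si](C)(C)C(C)(C)C)CCCCCC/C=C/CCCCC2 | intermediate (not isolated)
31 | O-TBS tri-O-MOM derivative of the target (R, E) | COCOc1cc2cc(c1)Oc1c(OCOC)cc(cc1OCOC)[C@H](O[Si](C)(C)C(C)(C)C)CCCCCC/C=C/CCCCC2 | intermediate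
32 | O-TBS tris-O-(trimethylsilyl) derivative of the target | C[Si](C)(C)Oc1cc2cc(c1)Oc1c(O[Si](C)(C)C)cc(cc1O[Si](C)(C)C)[C@H](O[Si](C)(C)C(C)(C)C)CCCCCC/C=C/CCCCC2 | intermediate (not isolated)
33 | O-TBS derivative of the target (three free phenols) | Oc1cc2cc(c1)Oc1c(O)cc(cc1O)[C@H](O[Si](C)(C)C(C)(C)C)CCCCCC/C=C/CCCCC2 | intermediate (not isolated)
34 | target (R, E) | Oc1cc2cc(c1)Oc1c(O)cc(cc1O)[C@H](O)CCCCCC/C=C/CCCCC2 | target

**Step count and risks**

Total steps: 15. Longest linear sequence: 9 steps (steps 6, 8, 9, 10, 11, 12, 13, 14, 15, from 12; the branch from 14 through step 7 is equally long).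

Steps most likely to fail:

Step 14 (key step). The chain may fold more slowly than a second phenoxide captures the aryne (oligomerisation), or the aryne may be lost to fluoride or solvent before ring closure. The fallback uses known chemistry, sets out from 11 and 26 and comes back at 31, and exchanges the order of the two bond-forming events. Phenol 26 and triflate 11 are first joined by the established intermolecular fluoride-induced aryne O-arylation (CsF, MeCN, rt, about 0.1 M, same regiocontrol by the C3 OMOM group) to give the open-chain diaryl ether tert-butyl{[(1R,8E)-9-iodo-1-{4-[3-(methoxymethoxy)-5-(pent-4-en-1-yl)phenoxy]-3,5-bis(methoxymethoxy)phenyl}non-8-en-1-yl]oxy}dimethylsilane F1. Its terminal alkene is hydroborated selectively with 9-BBN (the 1-iodoalkene is much less reactive) to the B-alkyl-9-BBN borane F2. An intramolecular B-alkyl Suzuki–Miyaura coupling (Pd(dppf)Cl2·CH2Cl2, AsPh3, aq. K3PO4, DMF–THF, 2 mM, rt), a well-precedented macrocyclisation, then closes the ring at C9–C10 with retention of the (E)-geometry and gives 31.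

Step 13. Oxidative addition into the aryl triflate or base-induced breakdown of the silyl triflate may compete with the wanted coupling, and the free phenoxide may slow transmetalation. The fallback sets out from 9 and 26 and comes back at 28; it moves the coupling to a stage with neither aryl triflate nor free phenol. Phenol 26 is O-allylated (allyl bromide, K2CO3, acetone, rt) to the allyl ether F3. Carbamate 9 is hydroborated with 9-BBN to the B-alkyl-9-BBN borane F4 and coupled with F3 (Pd(dppf)Cl2·CH2Cl2, AsPh3, aq. K3PO4, DMF–THF, rt) to the seco carbamate F5. DBU/Et2NH in MeCN liberates the seco 2-silylphenol F6 (not isolated), which PhNTf2 converts into the seco triflate allyl ether F7. Pd(PPh3)4 with morpholine in THF at rt then removes the allyl group (π-allyl formation is far faster than insertion into the hindered aryl triflate) and gives 28.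

Step 15. The silyl triflate may ionise the electron-rich benzylic C–O bond (loss of configuration or elimination), or the two MOM groups that flank the diaryl ether may be cleaved incompletely. The fallback sets out from 31 and comes back at 34; it takes the benzylic carbon to the ketone level while acid is used. TBAF (THF, rt) gives the tri-O-MOM alcohol F8. Dess–Martin periodinane (NaHCO3, CH2Cl2) gives the tri-O-MOM aryl ketone F9, in which no benzylic cation can form, so the three MOM groups can be removed with aq. HCl in MeOH–THF (40 °C) to give the triphenol ketone F10. Asymmetric transfer hydrogenation with RuCl[(R,R)-TsDPEN](p-cymene), HCO2H–Et3N, as in step 9, then sets the (R)-carbinol again and gives 34.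

Further compounds
F1 | step 14 | tert-butyl{[(1R,8E)-9-iodo-1-{4-[3-(methoxymethoxy)-5-(pent-4-en-1-yl)phenoxy]-3,5-bis(methoxymethoxy)phenyl}non-8-en-1-yl]oxy}dimethylsilane | COCOc1cc(CCCC=C)cc(c1)Oc1c(OCOC)cc(cc1OCOC)[C@H](O[Si](C)(C)C(C)(C)C)CCCCCC/C=C/I
F2 | step 14 | B-alkyl-9-BBN adduct of F1 (boron on the terminal carbon of the former pentenyl group) | COCOc1cc(CCCCCB2C3CCCC2CCC3)cc(c1)Oc1c(OCOC)cc(cc1OCOC)[C@H](O[Si](C)(C)C(C)(C)C)CCCCCC/C=C/I
F3 | step 13 | O-allyl ether of 26 | COCOc1cc(cc(OCOC)c1OCC=C)[C@H](O[Si](C)(C)C(C)(C)C)CCCCCC/C=C/I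
F4 | step 13 | B-alkyl-9-BBN adduct of 9 | CC(C)NC(=O)Oc1cc(CCCCCB2C3CCCC2CCC3)cc(OCOC)c1[Si](C)(C)C
F5 | step 13 | seco carbamate (ring B O-allyl, ring A N-isopropylcarbamate) | COCOc1cc(cc(OCOC)c1OCC=C)[C@H](O[Si](C)(C)C(C)(C)C)CCCCCC/C=C/CCCCCc1cc(OCOC)c([Si](C)(C)C)c(OC(=O)NC(C)C)c1
F6 | step 13 | seco 2-silylphenol (ring B O-allyl) | COCOc1cc(cc(OCOC)c1OCC=C)[C@H](O[Si](C)(C)C(C)(C)C)CCCCCC/C=C/CCCCCc1cc(OCOC)c([Si](C)(C)C)c(O)c1
F7 | step 13 | seco triflate allyl ether (O-allyl derivative of 28) | COCOc1cc(cc(OCOC)c1OCC=C)[C@H](O[Si](C)(C)C(C)(C)C)CCCCCC/C=C/CCCCCc1cc(OCOC)c([Si](C)(C)C)c(OS(=O)(=O)C(F)(F)F)c1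
F8 | step 15 | tri-O-MOM derivative of the target (free R carbinol) | COCOc1cc2cc(c1)Oc1c(OCOC)cc(cc1OCOC)[C@H](O)CCCCCC/C=C/CCCCC2
F9 | step 15 | tri-O-MOM macrocyclic aryl ketone | COCOc1cc2cc(c1)Oc1c(OCOC)cc(cc1OCOC)C(=O)CCCCCC/C=C/CCCCC2
F10 | step 15 | macrocyclic triphenol ketone | Oc1cc2cc(c1)Oc1c(O)cc(cc1O)C(=O)CCCCCC/C=C/CCCCC2
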